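The amounts of D are what differ here: X stands at 1.5 mM in both earlier runs and in the new flask, while D is 0.25 mM on Wednesday, 1 mM on Saturday and 0.50 mM in the new flask.

| flask | D | X | remark | time |
|---|---|---|---|---|
| Wednesday's | 0.25 mM | 1.5 mM | run made earlier |  |
| Saturday's | 1 mM | 1.5 mM | run made earlier |  |
| flask | 0.50 mM | 1.50 mM |  | 12 min |

| run | time / min | Z / % | D / % |
|---|---|---|---|
| Wednesday's | 0.833 | 8.1 | 68.8 |
| Wednesday's | 1.33 | 12.3 | 63.5 |
| Wednesday's | 1.50 | 13.1 | 61.4 |
| Wednesday's | 2.50 | 17.6 | 51.3 |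
| Wednesday's | 4.00 | 18.7 | 38.2 |
| Wednesday's | 5.00 | 17.4 | 32.0 |
| Wednesday's | 8.00 | 12.7 | 17.9 |
| Saturday's | 0.833 | 7.7 | 70.7 |
| Saturday's | 1.33 | 11.4 | 64.1 |
| Saturday's | 1.50 | 11.7 | 62.1 |
| Saturday's | 2.50 | 14.9 | 51.1 |
| Saturday's | 4.00 | 14.4 | 37.5 |
| Saturday's | 5.00 | 13.2 | 30.7 |
| Saturday's | 8.00 | 9.6 | 17.5 |

(scatter of a reading: 0.3 percentage points)
- a reading or a percentage of Z counts all its forms, free or not
* the moment within 12 min at which there is most Z
* the amount of Z, in percent of the D charged, at that time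

The highest Z readings are 18.7% at 4.00 min on Wednesday and 14.9% at 2.50 min on Saturday, and Z is falling by 8.00 min, so the peak stands well inside 12 min.

The charges step by equal factors, so define the log position w as the fraction of the way from Wednesday's charge to Saturday's on a logarithmic scale of D. The new charge is twice Wednesday's and Saturday's is twice the new one, so w = 0.500. Taking w of the way between the peak readings, in percent and in log time, gives 16.8% at 3.16 min.

The forecast, higher than this reckoning, named 17.5% at 3.4 min, seeing “an extra Z loss that depends on concentration”.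

The flask gives 17.0% at 3.25 min.

    Q ⇌ Z + L (K = 9.30 × 10⁻⁴ M, k = 0.0110 s⁻¹)
    D + L → G (k = 15.0 M⁻¹ s⁻¹)
    Z ⇌ E (K = 14.0, k = 0.00740 s⁻¹)
    D + X ⇌ Q (K = 260 M⁻¹, k = 12.0 M⁻¹ s⁻¹)
    J ⇌ Z, rate k5*(cs5 - [Z]) while solid is left; crystals form when [Z] > cs5 (solubility = 0.300 mM, k = 1.50 s⁻¹)

At 3.25 min, E already holds 16.1% of the D charged. Taking w between the readings at 4.00 min gives 16.6%, and the flask holds 16.6% at 4.07 min.

A second flask, with the same charges as the new flask but read at 3.0 min, is read close to the reckoned 3.16 min, so w of the way between the peak readings again gives about 16.8%. It holds 17.0% of Z.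

(The earlier runs and the new flask were computed for an exercise, noise included.)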